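**Retrosynthetic overview**
- Perrottetin E ⇐ BBr3 O-demethylation of its ring A/ring D dimethyl ether, in which the ring C hydroxyl is already free.
- Key disconnection: the diaryl ether bond between the ring B oxygen and the ring C carbon ortho to the ring C hydroxyl ⇐ proposed carbene O–H insertion of a phenol half (rings A–B) into an ortho-quinone diazide half (rings D–C).
- Quinone diazide ⇐ ortho-aminophenol ⇐ nitro diarylalkyne; phenol half ⇐ diarylalkyne; both CH2CH2 bridges ⇐ Sonogashira coupling of one alkyne (3-ethynylanisole) with 4-iodophenol or 4-iodo-2-nitrophenol, then hydrogenation.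
- No ring is built: all four benzene rings are bought; order of assembly is the A–B half, the D–C half, the B–O–C union, then deprotection.

Assumption: the target has no stereocentre and no stereogenic double bond, so the SMILES given is a single achiral compound and no step has to set configuration.

**Route**

Step 1
Reactants: 1 1-ethynyl-3-methoxybenzene; 2 4-iodophenol
Product: 3 4-[(3-methoxyphenyl)ethynyl]phenol
Conditions: PdCl2(PPh3)2 (2 mol%), CuI (4 mol%), Et3N (3 equiv), THF, 45 °C, Ar
Reagents that add atoms: none
Why: Sonogashira coupling of an aryl iodide with a terminal arylacetylene tolerates the free phenol and forms the first two-carbon bridge as an alkyne; no stereocentre is formed.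

Step 2
Reactants: 3 4-[(3-methoxyphenyl)ethynyl]phenol
Product: 4 4-[2-(3-methoxyphenyl)ethyl]phenol
Conditions: H2 (1 atm), 10% Pd/C, EtOAc, rt
Reagents that add atoms: none
Why: Heterogeneous catalytic hydrogenation saturates the diarylalkyne to the bibenzyl without touching the phenol or the methyl ether.

Step 3
Reactants: 1 1-ethynyl-3-methoxybenzene; 5 4-iodo-2-nitrophenol
Product: 6 4-[(3-methoxyphenyl)ethynyl]-2-nitrophenol
Conditions: PdCl2(PPh3)2 (3 mol%), CuI (5 mol%), Et3N (4 equiv), DMF, 60 °C, Ar
Reagents that add atoms: none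
Why: Sonogashira coupling at an aryl iodide that is activated by the meta nitro group, with the nitrophenoxide formed by Et3N acting only as a spectator.

Step 4
Reactants: 6 4-[(3-methoxyphenyl)ethynyl]-2-nitrophenol
Product: 7 2-amino-4-[2-(3-methoxyphenyl)ethyl]phenol
Conditions: H2 (1 atm), 10% Pd/C, EtOAc–MeOH (1:1), rt; filtered and concentrated under Ar
Reagents that add atoms: none
Why: One catalytic hydrogenation reduces the alkyne to the CH2CH2 bridge and the nitro group to the amine, giving the ortho-aminophenol, which is kept under argon because it is air-sensitive.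

Step 5
Reactants: 7 2-amino-4-[2-(3-methoxyphenyl)ethyl]phenol
Product: 8 6-diazo-4-[2-(3-methoxyphenyl)ethyl]cyclohexa-2,4-dien-1-one
Conditions: t-BuONO (1.3 equiv), CF3CO2H (5 mol%), CH2Cl2, 0 °C, dark, 7 added over 30 min; cold aq NaHCO3 wash, Na2SO4, concentrated at ≤20 °C
Reagents that add atoms: tert-butyl nitrite, CC(C)(C)ON=O
Why: Aprotic diazotization of an ortho-aminophenol (the same reaction type that turns anthranilic acid into benzenediazonium-2-carboxylate) gives the diazonium phenolate, which is the neutral ortho-quinone diazide; inverse addition keeps nitrite in excess and suppresses azo coupling.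

Step 6
Reactants: 8 6-diazo-4-[2-(3-methoxyphenyl)ethyl]cyclohexa-2,4-dien-1-one; 4 4-[2-(3-methoxyphenyl)ethyl]phenol
Product: 9 4-[2-(3-methoxyphenyl)ethyl]-2-{4-[2-(3-methoxyphenyl)ethyl]phenoxy}phenol
Conditions: Rh2(esp)2 (1 mol%; esp = 1,3-C6H4(CH2CMe2CO2)2), 4 (2.0 equiv, excess recovered), 4 Å MS, CH2Cl2, 0 °C → rt, dark; 8 added over 4 h by syringe pump
Reagents that add atoms: none
Why: Proposed new method: carbene O–H insertion of a phenol into a monocyclic ortho-quinone diazide to give an ortho-hydroxy diaryl ether; Rh2(esp)2 (a chelated dirhodium tetracarboxylate, divalent rhodium) expels N2 from 8 to give an electrophilic rhodium quinoid carbene (a rhodium-bound 2-oxidophenyl cation) at the carbon that carried the amino group, the hydroxyl oxygen of 4 adds to that carbon to give an aryloxonium ylide whose enolate oxygen is a phenolate, and a 1,4-proton shift from the oxonium to that oxygen releases the catalyst and the already aromatic 2-aryloxyphenol 9, so the C–O bond can form only ortho to the ring C hydroxyl and meta to the side chain; slow addition of 8 to excess 4 in a non-nucleophilic, nitrile-free solvent disfavours carbene dimerisation, attack on the anisole rings and a second arylation of the hindered, hydrogen-bonded hydroxyl of 9; closest known reaction type: dirhodium-carbene O–H insertion of phenols with alpha-diazo carbonyl compounds, together with carbene-transfer arylations from diazonaphthoquinones; no stereocentre is formed.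

Step 7
Reactants: 9 4-[2-(3-methoxyphenyl)ethyl]-2-{4-[2-(3-methoxyphenyl)ethyl]phenoxy}phenol
Product: 10 perrottetin E
Conditions: BBr3 (6 equiv), CH2Cl2, −78 °C → rt; H2O quench
Reagents that add atoms: none
Why: Lewis-acid O-demethylation with BBr3 cleaves both aryl methyl ethers through bromide attack on the boron-activated methyl groups, while the diaryl ether and the saturated bridges are inert.

**Compound list**
1 | 1-ethynyl-3-methoxybenzene | COc1cccc(C#C)c1 | starting material
2 | 4-iodophenol | Oc1ccc(I)cc1 | starting material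
3 | 4-[(3-methoxyphenyl)ethynyl]phenol | COc1cccc(C#Cc2ccc(O)cc2)c1 | intermediate
4 | 4-[2-(3-methoxyphenyl)ethyl]phenol | COc1cccc(CCc2ccc(O)cc2)c1 | intermediate
5 | 4-iodo-2-nitrophenol | Oc1ccc(I)cc1[N+](=O)[O-] | starting material
6 | 4-[(3-methoxyphenyl)ethynyl]-2-nitrophenol | COc1cccc(C#Cc2ccc(O)c([N+](=O)[O-])c2)c1 | intermediate
7 | 2-amino-4-[2-(3-methoxyphenyl)ethyl]phenol | COc1cccc(CCc2ccc(O)c(N)c2)c1 | intermediate
8 | 6-diazo-4-[2-(3-methoxyphenyl)ethyl]cyclohexa-2,4-dien-1-one | COc1cccc(CCC2=CC(=[N+]=[N-])C(=O)C=C2)c1 | intermediate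
9 | 4-[2-(3-methoxyphenyl)ethyl]-2-{4-[2-(3-methoxyphenyl)ethyl]phenoxy}phenol | COc1cccc(CCc2ccc(Oc3cc(CCc4cccc(OC)c4)ccc3O)cc2)c1 | intermediate
10 | perrottetin E, 4-[2-(3-hydroxyphenyl)ethyl]-2-{4-[2-(3-hydroxyphenyl)ethyl]phenoxy}phenol | Oc1cccc(CCc2ccc(Oc3cc(CCc4cccc(O)c4)ccc3O)cc2)c1 | target

**Step count**
Total step count: 7.
Longest linear sequence: 5 steps (steps 3, 4, 5, 6, 7); the other branch is steps 1, 2, 6, 7.

**Three steps most likely to fail**

Step 6 (the proposed new step). The quinoid carbene could instead attack an aromatic carbon of 4 or an anisole ring (biaryl formation), arylate the hydroxyl of 9 a second time, dimerise, or undergo Wolff ring contraction. Fallback, known chemistry, setting out from 1 and coming back at 10: commercial 5-bromo-2-methoxyphenol (COc1ccc(Br)cc1O) and 4-bromophenylboronic acid (OB(O)c1ccc(Br)cc1) are joined by Chan–Lam coupling (Cu(OAc)2, pyridine, 4 Å MS, CH2Cl2, air, rt) to give 4-bromo-2-(4-bromophenoxy)-1-methoxybenzene F1. Double Sonogashira coupling of this dibromide with 2.4 equiv of 1 (PdCl2(MeCN)2, XPhos, Cs2CO3, MeCN, 80 °C) gives 1-methoxy-4-[(3-methoxyphenyl)ethynyl]-2-{4-[(3-methoxyphenyl)ethynyl]phenoxy}benzene F2. Hydrogenation (H2, 10% Pd/C, EtOAc, rt) gives 1-methoxy-4-[2-(3-methoxyphenyl)ethyl]-2-{4-[2-(3-methoxyphenyl)ethyl]phenoxy}benzene F3, and BBr3 (CH2Cl2, −78 °C → rt) cleaves all three methyl ethers to give 10.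

Step 5. The neutral diazo oxide 8 is light- and heat-sensitive, and the electron-rich aminophenol can undergo azo coupling or oxidation during aprotic diazotization. Fallback, setting out from 7 and coming back at 8: 7 is diazotized under protic conditions (NaNO2, 48% aq HBF4, EtOH–H2O, 0 °C), where the amine is fully protonated, and the crystalline salt 2-hydroxy-5-[2-(3-methoxyphenyl)ethyl]benzenediazonium tetrafluoroborate F4 is filtered off and stored cold. Immediately before step 6 the salt is shaken with cold aqueous NaHCO3 and CH2Cl2, and the dried organic layer, which holds 8, is used at once without concentration.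

Step 3. The free ortho-nitrophenoxide can bind copper and slow the coupling, which favours alkyne homocoupling. Fallback, setting out from 4 and coming back at 7: 4 is nitrated chemoselectively ortho to the phenol with t-BuONO (THF, air, rt). This proceeds by O-nitrosation, homolysis and recombination of the phenoxyl radical with NO2, a pathway closed to the anisole ring, and gives 4-[2-(3-methoxyphenyl)ethyl]-2-nitrophenol F5. Hydrogenation (H2, 10% Pd/C, EtOAc–MeOH, rt) then gives 7, so steps 3 and 4 are no longer needed.

**Further compounds**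
F1 | step 6 | 4-bromo-2-(4-bromophenoxy)-1-methoxybenzene | COc1ccc(Br)cc1Oc1ccc(Br)cc1
F2 | step 6 | 1-methoxy-4-[(3-methoxyphenyl)ethynyl]-2-{4-[(3-methoxyphenyl)ethynyl]phenoxy}benzene | COc1cccc(C#Cc2ccc(Oc3cc(C#Cc4cccc(OC)c4)ccc3OC)cc2)c1
F3 | step 6 | 1-methoxy-4-[2-(3-methoxyphenyl)ethyl]-2-{4-[2-(3-methoxyphenyl)ethyl]phenoxy}benzene | COc1cccc(CCc2ccc(Oc3cc(CCc4cccc(OC)c4)ccc3OC)cc2)c1
F4 | step 5 | 2-hydroxy-5-[2-(3-methoxyphenyl)ethyl]benzenediazonium tetrafluoroborate | COc1cccc(CCc2ccc(O)c([N+]#N)c2)c1.F[B-](F)(F)F
F5 | step 3 | 4-[2-(3-methoxyphenyl)ethyl]-2-nitrophenol | COc1cccc(CCc2ccc(O)c([N+](=O)[O-])c2)c1
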